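The route rests on cutting the C4a–C8a bond of ring A, the 6-hydroxy-7-methoxycoumarin unit. Its benzene ring (C4a, C5, C6, C7, C8, C8a) is grown from a squarate-derived cyclobutenone. The key step exploits the para oxygens at C6 and C8a (O1), flanked by OMe at C7 and H at C8, plus C4 on C4a. All of these are preset in racemic 4-[(E)-3,3-diethoxyprop-1-enyl]-3-methoxy-4-(trimethylsilyloxy)cyclobut-2-enone. One reagent-free heating should turn it into a salicylaldehyde acetal whose C6 oxygen stays silylated, which blocks quinone formation. Acid unmasking, Perkin annulation with (coumarin-7-yloxy)acetic acid and deacetylation finish the target.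

Key step: step 4

Remark on the chemistry: coumarin locants are used for ring A throughout. The target has no stereocentre. The cyclobutenone carbinol derivatives and the transient dienone are racemic and drawn as one enantiomer.

Step 1
Reactants: 1 dimethyl squarate (3,4-dimethoxycyclobut-3-ene-1,2-dione)
Product: 3 methyl semisquarate (3-methoxycyclobut-3-ene-1,2-dione), via 4-hydroxy-2,3-dimethoxycyclobut-2-en-1-one 2 (not isolated)
Conditions: LiAlH(OtBu)3 (1.0 equiv), THF, −78 to −20 °C; 1 M HCl quench; crude in CH2Cl2, conc. HCl (cat.), rt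
Reagents that add atoms: water, O
Why: The bulky hydride should stop after one 1,2-reduction, and acid then ionises the allylic carbinol of 2, water adds at the neighbouring methoxy-bearing carbon and methanol leaves, which is the standard 1,2-addition/acid-hydrolysis route to 4-substituted 3-alkoxycyclobutenediones, run here with hydride as nucleophile; the stereocentre of racemic 2 vanishes in 3.

Step 2
Reactants: 4 3,3-diethoxyprop-1-yne
Product: 5 (E)-tributyl(3,3-diethoxyprop-1-en-1-yl)stannane
Conditions: Bu3SnH (1.1 equiv), Pd2(dba)3 (0.5 mol %), Cy3P·HBF4 (2 mol %), i-Pr2NEt (4 mol %), CH2Cl2, 0 °C to rt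
Reagents that add atoms: tributyltin hydride, CCCC[SnH](CCCC)CCCC
Why: Palladium-catalysed hydrostannation is a syn addition and so can only give the E alkene, while the bulky tricyclohexylphosphine ligand and the branched acetal carbon steer tin to the terminal carbon; any internal stannane would be removed on Et3N-deactivated silica.

Step 3
Reactants: 5 (E)-tributyl(3,3-diethoxyprop-1-en-1-yl)stannane; 3 methyl semisquarate
Product: 8 4-[(E)-3,3-diethoxyprop-1-en-1-yl]-3-methoxy-4-(trimethylsilyloxy)cyclobut-2-en-1-one (racemic), via (E)-3,3-diethoxyprop-1-enyllithium 6 (not isolated), via lithium alkoxide 7 (not isolated)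
Conditions: 5, n-BuLi (1.0 equiv), THF, −78 °C; cannulated into 3, THF, −78 °C; TMSCl (1.5 equiv), −78 to 0 °C; aq. NaHCO3
Reagents that add atoms: chlorotrimethylsilane, C[Si](C)(C)Cl
Why: Tin–lithium exchange keeps the E geometry, and the vinyllithium should undergo 1,2-addition at the carbonyl attached to the methoxy-bearing carbon because the other carbonyl is deactivated as a vinylogous ester; the new quaternary centre forms without facial bias (racemic, erased in step 4) and the alkoxide is silylated in the same flask at no cost in steps.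

Step 4
Reactants: 8 4-[(E)-3,3-diethoxyprop-1-en-1-yl]-3-methoxy-4-(trimethylsilyloxy)cyclobut-2-en-1-one
Product: 11 2-(diethoxymethyl)-5-methoxy-4-(trimethylsilyloxy)phenol, via dienylketene 9 (not isolated), via cyclohexa-2,4-dienone 10 (not isolated)
Conditions: toluene (0.02 M, degassed), 110 °C, argon, base-washed glassware
Reagents that add atoms: none
Why: On heating, the strained ring should open at C1–C4 in a conrotatory 4π process, and because an oxygen donor on C4 prefers the outward path, the propenyl arm swings inward and lies cis to the new ketene in 9. A disrotatory 6π electrocyclisation then joins the acetal-bearing alkene terminus to the ketene carbon (the future C4a–C8a bond), closing the six-membered carbocycle of ring A as dienone 10, whose single sp3 C–H enolises irreversibly to phenol 11. This is the known thermal ring expansion of 4-alkenyl-4-oxygenated cyclobutenones to hydroquinone derivatives (Moore-type rearrangement), an isomerisation that needs no reagent. The product gains no stereocentre, since the racemic centre of 8 is erased on ring opening, that of 10 on aromatisation, and the alkene geometry is lost as well. The selectivity required is torquoselectivity, secured by the outward preference of the OSiMe3 donor, while the pattern C6–O beside C7–OMe, C8–H, and C8a–O beside C4a follows from the connectivity of 8 alone. The silyl cap keeps the C6 oxygen blocked so that 11 cannot be oxidised to a quinone, and dilute, degassed, acid-free conditions protect the monosubstituted ketene and the acetal.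

Step 5
Reactants: 11 2-(diethoxymethyl)-5-methoxy-4-(trimethylsilyloxy)phenol (used crude)
Product: 12 2,5-dihydroxy-4-methoxybenzaldehyde
Conditions: 1 M HCl, THF, rt, argon
Reagents that add atoms: water, O
Why: Acid-catalysed acetal hydrolysis should be very fast because the oxocarbenium ion is stabilised by the ortho hydroxyl and para methoxy groups, and the aryl trimethylsilyl ether falls under the same conditions, so partly desilylated or ethanol-depleted material carried over from step 4 converges on 12.

Step 6
Reactants: 13 umbelliferone (7-hydroxycoumarin); 14 tert-butyl bromoacetate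
Product: 15 tert-butyl 2-[(2-oxo-2H-chromen-7-yl)oxy]acetate
Conditions: K2CO3, acetone, reflux
Reagents that add atoms: none
Why: Williamson ether synthesis of an acidic phenol with an activated primary bromide, using a carbonate base that does not open the lactone in acetone.

Step 7
Reactants: 15 tert-butyl 2-[(2-oxo-2H-chromen-7-yl)oxy]acetate
Product: 16 2-[(2-oxo-2H-chromen-7-yl)oxy]acetic acid
Conditions: TFA/CH2Cl2 (1:1), rt
Reagents that add atoms: none
Why: Acidolysis of the tert-butyl ester through the tert-butyl cation frees the acid without any base, so the coumarin lactone is never opened.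

Step 8
Reactants: 12 2,5-dihydroxy-4-methoxybenzaldehyde; 16 2-[(2-oxo-2H-chromen-7-yl)oxy]acetic acid
Product: 19 7-methoxy-2-oxo-3-[(2-oxo-2H-chromen-7-yl)oxy]-2H-chromen-6-yl acetate, via mixed anhydride 17 (not isolated), via aryl ester 18 (not isolated)
Conditions: Ac2O (solvent), Et3N (3 equiv), 110 °C, argon
Reagents that add atoms: acetic anhydride, CC(=O)OC(C)=O
Why: Perkin condensation in its Oglialoro form: acetic anhydride turns 16 into 17 and caps the phenols, reversible acyl exchange places the aryloxyacetyl group on the oxygen ortho to the aldehyde (18), and its CH2, far easier to enolise than an acetyl CH3, undergoes intramolecular aldol condensation and dehydration to close the pyranone ring, leaving the remote C6 phenol as its acetate.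

Step 9
Reactants: 19 7-methoxy-2-oxo-3-[(2-oxo-2H-chromen-7-yl)oxy]-2H-chromen-6-yl acetate
Product: 20 6-hydroxy-7-methoxy-3-[(2-oxo-2H-chromen-7-yl)oxy]-2H-chromen-2-one (target)
Conditions: HCl (cat., 1.25 M in MeOH), MeOH/THF, 40 °C
Reagents that add atoms: none
Why: Acid-catalysed transesterification removes the phenolic acetate, while both coumarin lactones remain in their favoured ring-closed form under acid and the C3 aryloxy linkage is inert.

Compound list

1 | dimethyl squarate | COC1=C(OC)C(=O)C1=O | starting material
2 | 4-hydroxy-2,3-dimethoxycyclobut-2-en-1-one (racemic, one enantiomer drawn) | COC1=C(OC)[C@@H](O)C1=O | intermediate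
3 | methyl semisquarate, 3-methoxycyclobut-3-ene-1,2-dione | COC1=CC(=O)C1=O | intermediate
4 | 3,3-diethoxyprop-1-yne | C#CC(OCC)OCC | starting material
5 | (E)-tributyl(3,3-diethoxyprop-1-en-1-yl)stannane | CCCC[Sn](CCCC)(CCCC)/C=C/C(OCC)OCC | intermediate
6 | (E)-3,3-diethoxyprop-1-enyllithium | [Li]/C=C/C(OCC)OCC | intermediate
7 | lithium 1-[(E)-3,3-diethoxyprop-1-enyl]-2-methoxy-4-oxocyclobut-2-en-1-olate (racemic, one enantiomer drawn) | CCOC(OCC)/C=C/[C@@]1([O-])C(OC)=CC1=O.[Li+] | intermediate
8 | 4-[(E)-3,3-diethoxyprop-1-en-1-yl]-3-methoxy-4-(trimethylsilyloxy)cyclobut-2-en-1-one (racemic, one enantiomer drawn) | CCOC(OCC)/C=C/[C@@]1(O[Si](C)(C)C)C(OC)=CC1=O | intermediate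
9 | (3Z,5E)-7,7-diethoxy-3-methoxy-4-(trimethylsilyloxy)hepta-1,3,5-trien-1-one | O=C=C\C(OC)=C(/C=C/C(OCC)OCC)O[Si](C)(C)C | intermediate
10 | 6-(diethoxymethyl)-3-methoxy-4-(trimethylsilyloxy)cyclohexa-2,4-dien-1-one (racemic, one enantiomer drawn) | CCOC(OCC)[C@@H]1C=C(O[Si](C)(C)C)C(OC)=CC1=O | intermediate
11 | 2-(diethoxymethyl)-5-methoxy-4-(trimethylsilyloxy)phenol | CCOC(OCC)c1cc(O[Si](C)(C)C)c(OC)cc1O | intermediate
12 | 2,5-dihydroxy-4-methoxybenzaldehyde | COc1cc(O)c(C=O)cc1O | intermediate
13 | umbelliferone | Oc1ccc2ccc(=O)oc2c1 | starting material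
14 | tert-butyl bromoacetate | CC(C)(C)OC(=O)CBr | starting material
15 | tert-butyl 2-[(2-oxo-2H-chromen-7-yl)oxy]acetate | CC(C)(C)OC(=O)COc1ccc2ccc(=O)oc2c1 | intermediate
16 | 2-[(2-oxo-2H-chromen-7-yl)oxy]acetic acid | OC(=O)COc1ccc2ccc(=O)oc2c1 | intermediate
17 | acetic 2-[(2-oxo-2H-chromen-7-yl)oxy]acetic anhydride | CC(=O)OC(=O)COc1ccc2ccc(=O)oc2c1 | intermediate
18 | 4-acetoxy-2-formyl-5-methoxyphenyl 2-[(2-oxo-2H-chromen-7-yl)oxy]acetate | COc1cc(OC(=O)COc2ccc3ccc(=O)oc3c2)c(C=O)cc1OC(C)=O | intermediate
19 | 7-methoxy-2-oxo-3-[(2-oxo-2H-chromen-7-yl)oxy]-2H-chromen-6-yl acetate | COc1cc2oc(=O)c(Oc3ccc4ccc(=O)oc4c3)cc2cc1OC(C)=O | intermediate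
20 | 6-hydroxy-7-methoxy-3-[(2-oxo-2H-chromen-7-yl)oxy]-2H-chromen-2-one | COc1cc2oc(=O)c(Oc3ccc4ccc(=O)oc4c3)cc2cc1O | target

Total step count: 9.
Longest linear sequence: 6 steps (1, 3, 4, 5, 8, 9 from dimethyl squarate; the same length from 3,3-diethoxyprop-1-yne through step 2).

Steps most likely to fail

Step 4. Two processes could erode the ring expansion.
- The acetal beside the newly formed phenol could lose ethanol while hot, followed by oligomerisation.
- The monosubstituted ketene could dimerise or be intercepted before it cyclises.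

The fallback sets out from 3 and 4 and comes back at 12. Compound 4 is deprotonated with n-BuLi (THF, −78 °C) to lithium 3,3-diethoxyprop-1-ynide F1. This adds to the same carbonyl of 3 and, after NH4Cl work-up, should give racemic 4-(3,3-diethoxyprop-1-ynyl)-4-hydroxy-3-methoxycyclobut-2-en-1-one F2. Heating F2 in toluene opens it to an enynylketene. That closes through the aryl/phenoxyl diradical (Moore cyclisation) with transfer of the hydroxyl hydrogen, giving 2-(diethoxymethyl)-5-methoxy-1,4-benzoquinone F3. No phenol flanks the acetal of F3 during the heating. Na2S2O4 in aqueous THF then reduces it to 2-(diethoxymethyl)-5-methoxybenzene-1,4-diol F4, and 1 M HCl added to the same flask delivers 12.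

Step 3. Four processes could compete with the wanted 1,2-addition.
- Conjugate addition at the unsubstituted ring CH.
- Proton abstraction by the basic vinyllithium.
- A second addition.
- Attack at the vinylogous ester carbonyl.

The fallback sets out from 3 and 4 and comes back at 11. The less basic and sterically slim lithium 3,3-diethoxyprop-1-ynide F1 is added to 3 at −78 °C and the alkoxide is capped with TMSCl. This should give racemic 4-(3,3-diethoxyprop-1-ynyl)-3-methoxy-4-(trimethylsilyloxy)cyclobut-2-en-1-one F5. Semihydrogenation (H2, Pd/CaCO3 poisoned with Pb(OAc)2, quinoline, EtOAc) leaves the vinylogous ester alkene untouched and gives 4-[(Z)-3,3-diethoxyprop-1-enyl]-3-methoxy-4-(trimethylsilyloxy)cyclobut-2-en-1-one F6. F6 is heated as in step 4, in xylene if closure is slower. Aromatisation erases the alkene geometry, so F6 converges on 11.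

Step 8. Two processes could lower the outcome.
- Acetyl groups could compete with the aryloxyacetyl group for the ortho oxygen, so that condensation runs through acetate.
- The electron-rich aldehyde could degrade thermally.

The fallback sets out from 16 and 12 and comes back at 20, and it avoids acetic anhydride altogether. Compound 16 is converted with oxalyl chloride and catalytic DMF (CH2Cl2, rt) into 2-[(2-oxo-2H-chromen-7-yl)oxy]acetyl chloride F7. Two equivalents of F7 with Et3N in CH2Cl2 acylate both phenols of 12, giving 2-formyl-5-methoxybenzene-1,4-diyl bis{2-[(2-oxo-2H-chromen-7-yl)oxy]acetate} F8. With more Et3N at reflux, the ortho ester of F8 undergoes intramolecular aldol condensation. The product is 7-methoxy-2-oxo-3-[(2-oxo-2H-chromen-7-yl)oxy]-2H-chromen-6-yl 2-[(2-oxo-2H-chromen-7-yl)oxy]acetate F9. The acid methanolysis of step 9 then cleaves the remaining phenolic ester to 20.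

Further compounds

F1 | step 4 | lithium 3,3-diethoxyprop-1-ynide | [Li]C#CC(OCC)OCC
F2 | step 4 | 4-(3,3-diethoxyprop-1-ynyl)-4-hydroxy-3-methoxycyclobut-2-en-1-one (racemic, one enantiomer drawn) | CCOC(OCC)C#C[C@@]1(O)C(OC)=CC1=O
F3 | step 4 | 2-(diethoxymethyl)-5-methoxy-1,4-benzoquinone | CCOC(OCC)C1=CC(=O)C(OC)=CC1=O
F4 | step 4 | 2-(diethoxymethyl)-5-methoxybenzene-1,4-diol | CCOC(OCC)c1cc(O)c(OC)cc1O
F5 | step 3 | 4-(3,3-diethoxyprop-1-ynyl)-3-methoxy-4-(trimethylsilyloxy)cyclobut-2-en-1-one (racemic, one enantiomer drawn) | CCOC(OCC)C#C[C@@]1(O[Si](C)(C)C)C(OC)=CC1=O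
F6 | step 3 | 4-[(Z)-3,3-diethoxyprop-1-enyl]-3-methoxy-4-(trimethylsilyloxy)cyclobut-2-en-1-one (racemic, one enantiomer drawn) | CCOC(OCC)/C=C\[C@@]1(O[Si](C)(C)C)C(OC)=CC1=O
F7 | step 8 | 2-[(2-oxo-2H-chromen-7-yl)oxy]acetyl chloride | ClC(=O)COc1ccc2ccc(=O)oc2c1
F8 | step 8 | 2-formyl-5-methoxybenzene-1,4-diyl bis{2-[(2-oxo-2H-chromen-7-yl)oxy]acetate} | COc1cc(OC(=O)COc2ccc3ccc(=O)oc3c2)c(C=O)cc1OC(=O)COc1ccc2ccc(=O)oc2c1
F9 | step 8 | 7-methoxy-2-oxo-3-[(2-oxo-2H-chromen-7-yl)oxy]-2H-chromen-6-yl 2-[(2-oxo-2H-chromen-7-yl)oxy]acetate | COc1cc2oc(=O)c(Oc3ccc4ccc(=O)oc4c3)cc2cc1OC(=O)COc1ccc2ccc(=O)oc2c1
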